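**Retrosynthetic overview**

1. Locants of the 3,7-dioxabicyclo[3.3.0]octane core: C-1 carbinol bridgehead, C-2 aryl CH of ring B, O-3, C-4, C-5 CH bridgehead, C-6 aryl CH of ring A, O-7, C-8. Ring A = C-5/C-6/O-7/C-8/C-1; ring B = C-1/C-2/O-3/C-4/C-5.
2. Target ⇒ deallylation ⇒ O-3–C-4 ether closure ⇒ lactone reduction ⇒ furofuranone (C-4 as lactone carbonyl) ⇒ key disconnection of the C-5–C-6 bond of ring A ⇒ ring B γ-lactone carrying on C-1 a spiro-1,3-dioxolane whose acetal carbon is C-6.
3. Enabling feature: in ring B the bridgehead CH (C-5) is flanked by the O-bound CH2 (C-4), which can be raised to a lactone carbonyl so that C-5 becomes enolisable. The tertiary hydroxyl on C-1 is 1,2-related to the ring A oxygen O-7 (through C-8), so C-6 can be tied to both oxygens as a spiro-acetal; ionising it at the C-1 oxygen leaves an oxocarbenium ion on O-7, four atoms from C-5.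
4. Spiro-acetal ⇒ diol lactone + O-allylvanillin; diol lactone ⇒ (2S,3S)-epoxy alcohol (asymmetric epoxidation, invertive lactonisation) ⇒ Stobbe half-ester ⇒ O-allylvanillin + dimethyl succinate.
5. Ring order: ring B as γ-lactone (step 6), temporary dioxolane (step 7), ring A through the C-5–C-6 bond (step 8), ring B opened by reduction and re-closed as the ether (steps 9 and 10).

Key step: step 8

Remark on the chemistry: L-(+)-diethyl tartrate is taken as the tartrate that gives (2S,3S)-epoxy alcohols from (E)-2-substituted cinnamyl alcohols; both phenols are carried as allyl ethers. Ar = 4-(allyloxy)-3-methoxyphenyl throughout.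

**Route**

Step 1
Reactants: 1 vanillin
Product: 2 4-(allyloxy)-3-methoxybenzaldehyde
Conditions: allyl bromide, K2CO3, DMF, 60 °C
Reagents that add atoms: allyl bromide C=CCBr
Why: Williamson O-allylation of the phenoxide is reliable and gives an ether that survives the alkoxide, hydride, peroxide and Lewis-acid steps and can be removed at the end without hydrogenolysis.

Step 2
Reactants: 2 4-(allyloxy)-3-methoxybenzaldehyde; 3 dimethyl succinate
Product: 4 (E)-4-Ar-3-(methoxycarbonyl)but-3-enoic acid
Conditions: NaOMe, MeOH, reflux; then aq. HCl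
Reagents that add atoms: none
Why: The Stobbe condensation (aldol addition, lactonisation to the paraconic ester, E1cB ring opening) should give the (E)-half-ester with the aryl group cis to the CH2CO2H arm and the two carboxyl groups already differentiated.

Step 3
Reactants: 4 (E)-4-Ar-3-(methoxycarbonyl)but-3-enoic acid
Product: 5 4-tert-butyl 1-methyl (E)-2-(Ar-methylidene)butanedioate
Conditions: tert-butyl 2,2,2-trichloroacetimidate, BF3·OEt2 (cat.), CH2Cl2/cyclohexane, rt
Reagents that add atoms: tert-butyl 2,2,2-trichloroacetimidate CC(C)(C)OC(=N)C(Cl)(Cl)Cl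
Why: Acid-catalysed O-alkylation of the free acid by the imidate (tert-butyl cation transfer) should install an ester that resists hydride at low temperature and can later leave as isobutene, without touching the alkene geometry.

Step 4
Reactants: 5 4-tert-butyl 1-methyl (E)-2-(Ar-methylidene)butanedioate
Product: 6 tert-butyl (E)-4-Ar-3-(hydroxymethyl)but-3-enoate
Conditions: i-Bu2AlH (2.2 equiv), CH2Cl2, −78 °C; aq. potassium sodium tartrate
Reagents that add atoms: none
Why: 1,2-Reduction of the conjugated methyl ester by i-Bu2AlH should stop at the (E)-allylic alcohol, because the bulky tert-butyl ester is attacked far more slowly at −78 °C.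

Step 5
Reactants: 6 tert-butyl (E)-4-Ar-3-(hydroxymethyl)but-3-enoate
Product: 7 tert-butyl 2-[(2S,3S)-3-Ar-2-(hydroxymethyl)oxiran-2-yl]acetate
Conditions: Ti(OiPr)4 (10 mol %), L-(+)-diethyl tartrate (12 mol %), t-BuOOH, 4 Å molecular sieves, CH2Cl2, −20 °C
Reagents that add atoms: tert-butyl hydroperoxide CC(C)(C)OO
Why: Sharpless–Katsuki asymmetric epoxidation of the (E)-2-substituted cinnamyl-type alcohol, in which the titanium tartrate complex delivers oxygen to one alkene face under reagent control, should set both epoxide carbons as (2S,3S).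

Step 6
Reactants: 7 tert-butyl 2-[(2S,3S)-3-Ar-2-(hydroxymethyl)oxiran-2-yl]acetate
Product: 8 (4S,5R)-5-Ar-4-hydroxy-4-(hydroxymethyl)oxolan-2-one
Conditions: CSA (10 mol %), CH2Cl2, −20 → 0 °C
Reagents that add atoms: none
Why: In this acid-triggered epoxide-opening lactonisation with neighbouring-group participation, the ester carbonyl oxygen should attack the benzylic epoxide carbon from the back (five-membered ring, inversion there, retention at the tertiary carbinol carbon) and the tert-butyl group should leave as isobutene, giving ring B as the γ-lactone with the aryl group cis to the tertiary hydroxyl.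

Step 7
Reactants: 8 (4S,5R)-5-Ar-4-hydroxy-4-(hydroxymethyl)oxolan-2-one; 2 4-(allyloxy)-3-methoxybenzaldehyde
Product: 9 (5S,6R)-2,6-di-Ar-1,3,7-trioxaspiro[4.4]nonan-8-one (both epimers at the acetal carbon)
Conditions: PPTS (10 mol %), 4 Å molecular sieves, PhMe, 80 °C
Reagents that add atoms: none
Why: Acid-catalysed acetalisation of the 1,2-diol (tertiary and primary hydroxyl) with the aryl aldehyde under removal of water should give the spiro-1,3-dioxolane, whose acetal carbon forms as an inconsequential mixture of epimers because this centre is ionised in step 8.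

Step 8
Reactants: 9 (5S,6R)-2,6-di-Ar-1,3,7-trioxaspiro[4.4]nonan-8-one
Product: 11 (3R,3aS,6S,6aR)-3,6-di-Ar-3a-(trimethylsilyloxy)tetrahydro-1H,3H-furo[3,4-c]furan-1-one, via silyl ketene acetal 10 (not isolated)
Conditions: Me3SiOTf (2.5 equiv), i-Pr2NEt (1.5 equiv), CH2Cl2, −78 → 0 °C; sat. aq. NaHCO3
Reagents that add atoms: trimethylsilyl trifluoromethanesulfonate C[Si](C)(C)OS(=O)(=O)C(F)(F)F
Why: Proposed new method: Me3SiOTf and i-Pr2NEt turn the lactone into silyl ketene acetal 10 while Me3SiOTf ionises the spiro-dioxolane at its bond to the tertiary oxygen, which leaves an (E)-configured, aryl-stabilised oxocarbenium ion on the primary oxygen (the later O-7) and caps the C-1 oxygen as its silyl ether; the ketene acetal carbon (the later C-5) then adds to the oxocarbenium carbon (the later C-6) and the silyl group leaves the resulting carbonyl oxygen, which regenerates the lactone. The closest known reaction types are the Petasis–Ferrier rearrangement of cyclic enol acetals (oxocarbenium and enolate recombining to an oxacycle), the one-pot enol silane formation and Mukaiyama-type addition to acetals with a silyl triflate and an amine, and the aldol-type closure that ends the Lewis-acid (3+2) annulation of aldehydes with donor–acceptor cyclopropanes; new is the intramolecular use on a lactone that carries the acetal as a spiro ring on its β-carbon. Ring A closes in a 5-(enolexo)-endo-trig mode onto the C=O+ unit, the mode by which 1,3-dioxolanes themselves form, and ring B is already in place. C-5 is set by the tether, since the OCH2 arm on C-1 reaches only the enol face on its own side and so forces the cis ring fusion with H-5 syn to the C-1 oxygen; C-6 is set by the (E)-oxocarbenium geometry and by the aryl group taking the convex (exo) side of the forming bicycle, away from the lactone ring. The step needs the productive ionisation mode and C–C bond formation ahead of β-elimination of the C-1 oxygen from the ketene acetal: both acetal C–O bonds ionise reversibly but only the ion on the primary oxygen can close a five-membered ring (the other could only give an oxetane), and the oxocarbenium ion is already present at −78 °C when the slower soft enolisation starts, so each ketene acetal is formed next to its electrophile.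

Step 9
Reactants: 11 (3R,3aS,6S,6aR)-3,6-di-Ar-3a-(trimethylsilyloxy)tetrahydro-1H,3H-furo[3,4-c]furan-1-one
Product: 13 (3S,4R,5S)-5-Ar-3-[(R)-Ar(hydroxy)methyl]-4-(hydroxymethyl)oxolan-3-ol, via silyl ether diol 12 (not isolated)
Conditions: LiAlH4, THF, 0 °C; H2O/NaOH work-up; then K2CO3, MeOH, rt
Reagents that add atoms: none
Why: Hydride reduction of the lactone by LiAlH4 should give the 1,4-diol without touching any stereocentre, the tertiary silyl ether guarding against retro-aldol opening during the reduction and then being removed by base-catalysed methanolysis.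

Step 10
Reactants: 13 (3S,4R,5S)-5-Ar-3-[(R)-Ar(hydroxy)methyl]-4-(hydroxymethyl)oxolan-3-ol
Product: 15 (1S,2R,5R,6S)-2,6-di-Ar-3,7-dioxabicyclo[3.3.0]octan-1-ol, via primary mesylate 14 (not isolated)
Conditions: MsCl (1.1 equiv), pyridine, CH2Cl2, 0 → 40 °C
Reagents that add atoms: none
Why: Selective sulfonylation of the primary hydroxyl followed by 5-exo-tet Williamson-type closure by the benzylic hydroxyl should re-close ring B as the cyclic ether with retention at the benzylic carbon, since no bond to that carbon is broken.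

Step 11
Reactants: 15 (1S,2R,5R,6S)-2,6-di-Ar-3,7-dioxabicyclo[3.3.0]octan-1-ol
Product: 16 8-hydroxypinoresinol
Conditions: Pd(PPh3)4 (5 mol %), K2CO3, MeOH, rt
Reagents that add atoms: none
Why: In this Tsuji–Trost-type deallylation, zerovalent palladium should ionise each aryl allyl ether to a π-allyl complex and a phenoxide while methanol takes up the allyl group, freeing both phenols under conditions that leave the benzylic ethers and the tertiary alcohol untouched.

**Compound list**

1 | vanillin (4-hydroxy-3-methoxybenzaldehyde) | COc1cc(C=O)ccc1O | starting material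
2 | 4-(allyloxy)-3-methoxybenzaldehyde | C=CCOc1ccc(C=O)cc1OC | intermediate
3 | dimethyl succinate | COC(=O)CCC(=O)OC | starting material
4 | (E)-4-Ar-3-(methoxycarbonyl)but-3-enoic acid (aryl cis to CH2CO2H) | OC(=O)C/C(C(=O)OC)=C\c1ccc(OCC=C)c(OC)c1 | intermediate
5 | 4-tert-butyl 1-methyl (E)-2-(Ar-methylidene)butanedioate | CC(C)(C)OC(=O)C/C(C(=O)OC)=C\c1ccc(OCC=C)c(OC)c1 | intermediate
6 | tert-butyl (E)-4-Ar-3-(hydroxymethyl)but-3-enoate | CC(C)(C)OC(=O)C/C(CO)=C\c1ccc(OCC=C)c(OC)c1 | intermediate
7 | tert-butyl 2-[(2S,3S)-3-Ar-2-(hydroxymethyl)oxiran-2-yl]acetate | CC(C)(C)OC(=O)C[C@@]1(CO)O[C@H]1c2ccc(OCC=C)c(OC)c2 | intermediate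
8 | (4S,5R)-5-Ar-4-hydroxy-4-(hydroxymethyl)oxolan-2-one | O=C1C[C@](O)(CO)[C@@H](c2ccc(OCC=C)c(OC)c2)O1 | intermediate
9 | (5S,6R)-2,6-di-Ar-1,3,7-trioxaspiro[4.4]nonan-8-one, both epimers at the acetal carbon C-2 | O=C1C[C@]2(COC(c3ccc(OCC=C)c(OC)c3)O2)[C@@H](c4ccc(OCC=C)c(OC)c4)O1 | intermediate
10 | (5S,6R)-2,6-di-Ar-8-(trimethylsilyloxy)-1,3,7-trioxaspiro[4.4]non-8-ene (silyl ketene acetal of 9, not isolated) | C[Si](C)(C)OC1=C[C@]2(COC(c3ccc(OCC=C)c(OC)c3)O2)[C@@H](c4ccc(OCC=C)c(OC)c4)O1 | intermediate
11 | (3R,3aS,6S,6aR)-3,6-di-Ar-3a-(trimethylsilyloxy)tetrahydro-1H,3H-furo[3,4-c]furan-1-one (cis-fused, both aryl groups exo) | C=CCOc1ccc([C@H]2OC[C@]3(O[Si](C)(C)C)[C@@H](c4ccc(OCC=C)c(OC)c4)OC(=O)[C@H]23)cc1OC | intermediate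
12 | (R)-Ar[(3S,4R,5S)-5-Ar-4-(hydroxymethyl)-3-(trimethylsilyloxy)oxolan-3-yl]methanol (not isolated) | C=CCOc1ccc([C@H]2OC[C@](O[Si](C)(C)C)([C@H](O)c3ccc(OCC=C)c(OC)c3)[C@@H]2CO)cc1OC | intermediate
13 | (3S,4R,5S)-5-Ar-3-[(R)-Ar(hydroxy)methyl]-4-(hydroxymethyl)oxolan-3-ol | C=CCOc1ccc([C@H]2OC[C@](O)([C@H](O)c3ccc(OCC=C)c(OC)c3)[C@@H]2CO)cc1OC | intermediate
14 | [(2S,3R,4S)-2-Ar-4-hydroxy-4-[(R)-Ar(hydroxy)methyl]oxolan-3-yl]methyl methanesulfonate (not isolated) | C=CCOc1ccc([C@H]2OC[C@](O)([C@H](O)c3ccc(OCC=C)c(OC)c3)[C@@H]2COS(C)(=O)=O)cc1OC | intermediate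
15 | (1S,2R,5R,6S)-2,6-di-Ar-3,7-dioxabicyclo[3.3.0]octan-1-ol (di-O-allyl-8-hydroxypinoresinol) | C=CCOc1ccc([C@H]2OC[C@]3(O)[C@@H](c4ccc(OCC=C)c(OC)c4)OC[C@H]23)cc1OC | intermediate
16 | 8-hydroxypinoresinol, (1S,2R,5R,6S)-2,6-bis(4-hydroxy-3-methoxyphenyl)-3,7-dioxabicyclo[3.3.0]octan-1-ol | COc1cc([C@H]2OC[C@]3(O)[C@@H](c4ccc(O)c(OC)c4)OC[C@H]23)ccc1O | target

**Totals**

Total step count: 11. Longest linear sequence: 11 steps (1 → 16); aldehyde 2 enters a second time in step 7.

**Steps most likely to fail**

Step 8 (key step, proposed new method). What may go wrong: β-elimination of the C-1 oxygen from the silyl ketene acetal, or ionisation of the benzylic lactone C–O bond, may outrun C–C bond formation. The fallback sets out from compound 8 and comes back at compound 13, using known chemistry.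

Compound 8 is silylated at the primary hydroxyl (t-BuMe2SiCl, imidazole, DMF) to give the silyl ether F1. F1 is converted with LiN(i-Pr)2 (2.2 equiv, THF, −78 °C) into its alkoxide enolate, a Fráter–Seebach-type dianion that cannot eliminate because the β-oxygen is an alkoxide. This adds to aldehyde 2 in an intermolecular aldol reaction that makes the C-5–C-6 bond anti to the alkoxide and gives the aldol F2 (carbinol epimers; C-5 remains epimerisable, and only the cis-fusable epimer can close the bicycle). Bu4NF removes the silyl group to give the triol lactone F3. A trace of CSA in CH2Cl2 should ionise the electron-rich benzylic alcohol, and capture by the primary hydroxyl closes ring A through the C-6–O-7 bond with the aryl group on the convex face, giving the hydroxy furofuranone F4. Reduction of F4 with LiAlH4 gives triol 13.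

Step 6. What may go wrong: partial loss of stereospecificity at the benzylic carbon if the epoxide opens through a free cation of the electron-rich aryl group, or hydride-shift rearrangement of that cation. The fallback sets out from compound 4 and comes back at compound 8; it replaces the ester by a far better neighbouring group, so that ring closure can run under nearly neutral conditions.

The potassium salt of 4 (KOH, 1 equiv) is reduced at the conjugated ester with LiBH4 in THF and acidified to give the arylidene lactone F5. Aminolysis with pyrrolidine and AlMe3 in CH2Cl2 gives the hydroxy amide F6. The same asymmetric epoxidation (Ti(OiPr)4, L-(+)-diethyl tartrate, t-BuOOH) gives the epoxy amide F7. With PPTS in wet THF the amide oxygen should open the epoxide at the benzylic carbon with inversion, and hydrolysis of the iminium ether releases pyrrolidine and gives 8.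

Step 10. What may go wrong: poor site selectivity of sulfonylation, with activation of the benzylic hydroxyl leading to ionisation and epimerisation at C-2. The fallback sets out from compound 11 and comes back at compound 15; it never opens ring B.

Compound 11 is reduced with i-Bu2AlH (CH2Cl2, −78 °C) to the lactol F8. Et3SiH and BF3·OEt2 at −78 °C reduce the lactol through its cyclic oxocarbenium ion to the silyl ether F9. K2CO3 in MeOH removes the silyl group to give 15.

**Further compounds**

F1 | step 8 | (4S,5R)-5-Ar-4-{[tert-butyl(dimethyl)silyl]oxymethyl}-4-hydroxyoxolan-2-one | O=C1C[C@](O)(CO[Si](C)(C)C(C)(C)C)[C@@H](c2ccc(OCC=C)c(OC)c2)O1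
F2 | step 8 | (3R,4S,5R)-5-Ar-3-[Ar(hydroxy)methyl]-4-{[tert-butyl(dimethyl)silyl]oxymethyl}-4-hydroxyoxolan-2-one (carbinol epimers) | O=C1[C@H](C(O)c2ccc(OCC=C)c(OC)c2)[C@](O)(CO[Si](C)(C)C(C)(C)C)[C@@H](c3ccc(OCC=C)c(OC)c3)O1
F3 | step 8 | (3R,4S,5R)-5-Ar-3-[Ar(hydroxy)methyl]-4-hydroxy-4-(hydroxymethyl)oxolan-2-one (carbinol epimers) | O=C1[C@H](C(O)c2ccc(OCC=C)c(OC)c2)[C@](O)(CO)[C@@H](c3ccc(OCC=C)c(OC)c3)O1
F4 | step 8 | (3R,3aS,6S,6aR)-3,6-di-Ar-3a-hydroxytetrahydro-1H,3H-furo[3,4-c]furan-1-one | C=CCOc1ccc([C@H]2OC[C@]3(O)[C@@H](c4ccc(OCC=C)c(OC)c4)OC(=O)[C@H]23)cc1OC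
F5 | step 6 | (E)-4-(Ar-methylidene)oxolan-2-one | O=C1C/C(=C\c2ccc(OCC=C)c(OC)c2)CO1
F6 | step 6 | (E)-4-Ar-3-(hydroxymethyl)-1-(pyrrolidin-1-yl)but-3-en-1-one | O=C(C/C(CO)=C\c1ccc(OCC=C)c(OC)c1)N1CCCC1
F7 | step 6 | 2-[(2S,3S)-3-Ar-2-(hydroxymethyl)oxiran-2-yl]-1-(pyrrolidin-1-yl)ethan-1-one | O=C(C[C@@]1(CO)O[C@H]1c2ccc(OCC=C)c(OC)c2)N3CCCC3
F8 | step 10 | (3R,3aS,6S,6aR)-3,6-di-Ar-3a-(trimethylsilyloxy)tetrahydro-1H,3H-furo[3,4-c]furan-1-ol (both anomers) | C=CCOc1ccc([C@H]2OC[C@]3(O[Si](C)(C)C)[C@@H](c4ccc(OCC=C)c(OC)c4)OC(O)[C@H]23)cc1OC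
F9 | step 10 | (1S,2R,5R,6S)-2,6-di-Ar-1-(trimethylsilyloxy)-3,7-dioxabicyclo[3.3.0]octane | C=CCOc1ccc([C@H]2OC[C@]3(O[Si](C)(C)C)[C@@H](c4ccc(OCC=C)c(OC)c4)OC[C@H]23)cc1OC
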